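The C12–C13 bond is made by an iron-catalysed, alkoxide-directed carbomagnesiation that also sets the Z olefin. The route has 9 steps, with a longest linear sequence of 6.

The route rests on disconnecting the side chain between C12, the second methylene out from the decalin, and C13, the olefinic carbon that carries the hydroxymethyl group. The key step is an iron-catalysed, alkoxide-directed syn-carbomagnesiation: a homodrimenyl Grignard reagent made from (+)-sclareolide adds across the C13≡C14 triple bond of an (R)-3-furyl homopropargylic alcohol. It exploits the C16 hydroxyl beside the five-membered ring, which is homopropargylic to that alkyne: its alkoxide delivers the alkyl group to the distal carbon C13, and syn addition sets the Z-trisubstituted C13=C14 olefin in the same operation. The furan is a latent butenolide ring, unveiled last by photooxygenation and reduction.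

Key step: step 7

Remark (numbering): decalin carbons C1–C10 as in drimanes (C8 bears the vinylic methyl, C9 the side chain); side chain C11 and C12 (CH2CH2), C13 (olefinic carbon bearing CH2OH), C14 (olefinic CH), C15 (CH2), C16 (carbinol carbon), then the butenolide ring.

Remark (assumption): (R)-TRIP, (R)-3,3'-bis(2,4,6-triisopropylphenyl)-1,1'-binaphthyl-2,2'-diyl hydrogen phosphate, is assumed to direct the allenyl group to the Re face of furan-3-carbaldehyde, as expected by analogy with aryl aldehydes; the antipodal acid would be used if the opposite sense were found.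

Step 1
Reactants: 1 (+)-sclareolide
Product: 2 methyl 2-[(4aS,8aS)-2,5,5,8a-tetramethyl-3,4,4a,5,6,7,8,8a-octahydronaphthalen-1-yl]acetate
Conditions: conc. H2SO4, MeOH, reflux
Reagents that add atoms: methanol, CO
Why: Acid ionises the tertiary C8–O bond of the lactone, E1 loss of the C9 proton under equilibrating conditions should favour the tetrasubstituted Δ8(9) olefin, and Fischer esterification traps the liberated acid (dehydrative lactone methanolysis); C5 and C10 are untouched.

Step 2
Reactants: 2 methyl ester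
Product: 3 2-[(4aS,8aS)-2,5,5,8a-tetramethyl-3,4,4a,5,6,7,8,8a-octahydronaphthalen-1-yl]ethanol
Conditions: LiAlH4, THF, 0 °C to rt; Fieser work-up
Reagents that add atoms: none
Why: Hydride reduction of the ester to the primary alcohol (LiAlH4 reduction) leaves the isolated tetrasubstituted olefin alone.

Step 3
Reactants: 3 homoallylic alcohol
Product: 4 (4aS,8aS)-1-(2-bromoethyl)-2,5,5,8a-tetramethyl-3,4,4a,5,6,7,8,8a-octahydronaphthalene
Conditions: CBr4, PPh3, CH2Cl2, 0 °C to rt
Reagents that add atoms: carbon tetrabromide, BrC(Br)(Br)Br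
Why: The Appel reaction displaces the alkoxyphosphonium of the primary alcohol by bromide (SN2) under neutral conditions that should not isomerise the acid-sensitive olefin.

Step 4
Reactants: 5 furan-3-carbaldehyde; 6 allenylboronic acid pinacol ester
Product: 8 (R)-1-(furan-3-yl)but-3-yn-1-ol, via pinacol borate ester 7 (not isolated)
Conditions: (R)-TRIP (10 mol%), 4 Å MS, toluene, 0 °C; aqueous work-up
Reagents that add atoms: none
Why: In this chiral phosphoric acid-catalysed propargylation the acid activates the boronate in a closed six-membered SE2′ transition state and should direct the allenyl group to the Re face of the aldehyde, which sets the (R)-carbinol C16; the borate is hydrolysed on work-up.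

Step 5
Reactants: 8 (R)-1-(furan-3-yl)but-3-yn-1-ol
Product: 10 (R)-5-(furan-3-yl)pent-2-yne-1,5-diol, via dilithio alkoxide-acetylide 9 (not isolated)
Conditions: n-BuLi (2.1 equiv), THF, −78 °C; (CH2O)n, −78 °C to rt; aq. NH4Cl
Reagents that add atoms: formaldehyde (as paraformaldehyde), C=O
Why: The alkoxide-acetylide dianion should react with formaldehyde at the more nucleophilic acetylide carbon (alkynylation of an aldehyde), without touching the stereocentre.

Step 6
Reactants: 10 (R)-5-(furan-3-yl)pent-2-yne-1,5-diol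
Product: 11 (R)-5-[(tert-butyldimethylsilyl)oxy]-1-(furan-3-yl)pent-3-yn-1-ol
Conditions: TBSCl (1.05 equiv), imidazole, CH2Cl2, −20 to 0 °C
Reagents that add atoms: tert-butyldimethylsilyl chloride, CC(C)(C)[Si](C)(C)Cl
Why: The unhindered primary propargylic hydroxyl is silylated much faster than the secondary furyl carbinol (selective silyl ether formation), which masks the oxygen that would otherwise compete as a directing group in step 7.

Step 7
Reactants: 4 homodrimenyl bromide; 11 silyl-protected homopropargylic alcohol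
Product: 15 (1R,3Z)-4-[(tert-butyldimethylsilyloxy)methyl]-1-(furan-3-yl)-6-[(4aS,8aS)-2,5,5,8a-tetramethyl-3,4,4a,5,6,7,8,8a-octahydronaphthalen-1-yl]hex-3-en-1-ol, via Grignard reagent 12 (not isolated), via bromomagnesium alkoxide 13 (not isolated), via alkenylmagnesium adduct 14 (not isolated)
Conditions: 4, Mg, THF, rt; separately 11, MeMgBr (1.0 equiv), THF, 0 °C; then Fe(acac)3 (15 mol%), dppe (15 mol%), Grignard solution (2.5 equiv), THF, 0 °C to rt; aq. NH4Cl
Reagents that add atoms: none
Why: The Grignard reagent reduces Fe(acac)3 to a low-valent alkyliron species that binds the C16 magnesium alkoxide, and intramolecular syn-carboferration of the C13≡C14 triple bond places iron on the proximal carbon C14 (five-membered oxaferracycle) and the homodrimenyl group on the distal carbon C13; transmetalation to magnesium gives alkenyl Grignard 14, which is protonated with retention. The closest known reaction type is the iron-catalysed alkoxide-directed carbomagnesiation of propargylic and homopropargylic alcohols with alkyl Grignard reagents. No ring of the product is closed (the metallacycle is transient) and no new stereocentre is formed; the stereo-element created is the C13=C14 geometry, which should be Z because carbon and metal (later hydrogen) add to the same face of the alkyne. The step needs regiocontrol (alkyl to C13, not C14), which the C16 alkoxide tether secures while the only other oxygen is masked as a bulky, poorly coordinating silyl ether. It also needs carbometalation to outrun β-hydride elimination of the alkyliron, for which the bisphosphine ligand and the excess of the cheap sclareolide-derived Grignard reagent are provided. The C16 stereocentre, the furan and the silyl ether are spectators towards Grignard reagents.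

Step 8
Reactants: 15 silyl ether
Product: 16 (2Z,5R)-5-(furan-3-yl)-2-{2-[(4aS,8aS)-2,5,5,8a-tetramethyl-3,4,4a,5,6,7,8,8a-octahydronaphthalen-1-yl]ethyl}pent-2-ene-1,5-diol
Conditions: TBAF, THF, 0 °C to rt
Reagents that add atoms: none
Why: Fluoride cleaves the Si–O bond (desilylation) without affecting the furan, the olefins or the stereocentres.

Step 9
Reactants: 16 furan diol
Product: 19 4-{(1R,3Z)-1-hydroxy-4-(hydroxymethyl)-6-[(4aS,8aS)-2,5,5,8a-tetramethyl-3,4,4a,5,6,7,8,8a-octahydronaphthalen-1-yl]hex-3-en-1-yl}furan-2(5H)-one, via furan endoperoxide 17 (not isolated), via hydroxybutenolide 18 (not isolated)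
Conditions: O2, hν, rose bengal (cat.), i-Pr2NEt, CH2Cl2, −78 °C; then NaBH4, EtOH, −78 to 0 °C; then 1 M HCl to pH 3
Reagents that add atoms: dioxygen, O=O
Why: [4+2] cycloaddition of singlet oxygen to the furan and Kornblum–DeLaMare fragmentation of the endoperoxide by the hindered base at the C–H remote from the substituent should give the 4-substituted 5-hydroxybutenolide, whose masked aldehyde is reduced by borohydride and relactonises on acidification to the 4-substituted butenolide; at −78 °C the furan is expected to react faster than the hindered tetrasubstituted and the trisubstituted olefins.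

Compound list
1 | (+)-sclareolide, (3aR,5aS,9aS,9bR)-3a,6,6,9a-tetramethyldecahydronaphtho[2,1-b]furan-2(1H)-one | O=C1C[C@@H]2[C@@]3(C)CCCC(C)(C)[C@@H]3CC[C@@]2(C)O1 | starting material
2 | methyl 2-[(4aS,8aS)-2,5,5,8a-tetramethyl-3,4,4a,5,6,7,8,8a-octahydronaphthalen-1-yl]acetate | CC1=C(CC(=O)OC)[C@@]2(C)CCCC(C)(C)[C@@H]2CC1 | intermediate
3 | 2-[(4aS,8aS)-2,5,5,8a-tetramethyl-3,4,4a,5,6,7,8,8a-octahydronaphthalen-1-yl]ethanol | CC1=C(CCO)[C@@]2(C)CCCC(C)(C)[C@@H]2CC1 | intermediate
4 | (4aS,8aS)-1-(2-bromoethyl)-2,5,5,8a-tetramethyl-3,4,4a,5,6,7,8,8a-octahydronaphthalene | CC1=C(CCBr)[C@@]2(C)CCCC(C)(C)[C@@H]2CC1 | intermediate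
5 | furan-3-carbaldehyde | O=Cc1ccoc1 | starting material
6 | allenylboronic acid pinacol ester, 4,4,5,5-tetramethyl-2-(propa-1,2-dienyl)-1,3,2-dioxaborolane | C=C=CB1OC(C)(C)C(C)(C)O1 | starting material
7 | (R)-2-{[1-(furan-3-yl)but-3-yn-1-yl]oxy}-4,4,5,5-tetramethyl-1,3,2-dioxaborolane (not isolated) | C#CC[C@@H](OB1OC(C)(C)C(C)(C)O1)c1ccoc1 | intermediate
8 | (R)-1-(furan-3-yl)but-3-yn-1-ol | C#CC[C@@H](O)c1ccoc1 | intermediate
9 | lithium (R)-1-(furan-3-yl)-4-lithiobut-3-yn-1-olate (not isolated) | [Li]C#CC[C@@H](O[Li])c1ccoc1 | intermediate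
10 | (R)-5-(furan-3-yl)pent-2-yne-1,5-diol | OCC#CC[C@@H](O)c1ccoc1 | intermediate
11 | (R)-5-[(tert-butyldimethylsilyl)oxy]-1-(furan-3-yl)pent-3-yn-1-ol | CC(C)(C)[Si](C)(C)OCC#CC[C@@H](O)c1ccoc1 | intermediate
12 | {2-[(4aS,8aS)-2,5,5,8a-tetramethyl-3,4,4a,5,6,7,8,8a-octahydronaphthalen-1-yl]ethyl}magnesium bromide (not isolated) | CC1=C(CC[Mg]Br)[C@@]2(C)CCCC(C)(C)[C@@H]2CC1 | intermediate
13 | bromomagnesium (R)-5-[(tert-butyldimethylsilyl)oxy]-1-(furan-3-yl)pent-3-yn-1-olate (not isolated) | CC(C)(C)[Si](C)(C)OCC#CC[C@@H](O[Mg]Br)c1ccoc1 | intermediate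
14 | bis(bromomagnesium) adduct: C16 alkoxide and C14 alkenylmagnesium, Mg on C14 cis to the new C12–C13 bond (not isolated) | CC1=C(CC/C(=C(\[Mg]Br)C[C@@H](O[Mg]Br)c2ccoc2)CO[Si](C)(C)C(C)(C)C)[C@@]2(C)CCCC(C)(C)[C@@H]2CC1 | intermediate
15 | (1R,3Z)-4-[(tert-butyldimethylsilyloxy)methyl]-1-(furan-3-yl)-6-[(4aS,8aS)-2,5,5,8a-tetramethyl-3,4,4a,5,6,7,8,8a-octahydronaphthalen-1-yl]hex-3-en-1-ol | CC1=C(CC/C(=C/C[C@@H](O)c2ccoc2)CO[Si](C)(C)C(C)(C)C)[C@@]2(C)CCCC(C)(C)[C@@H]2CC1 | intermediate
16 | (2Z,5R)-5-(furan-3-yl)-2-{2-[(4aS,8aS)-2,5,5,8a-tetramethyl-3,4,4a,5,6,7,8,8a-octahydronaphthalen-1-yl]ethyl}pent-2-ene-1,5-diol | CC1=C(CC/C(=C/C[C@@H](O)c2ccoc2)CO)[C@@]2(C)CCCC(C)(C)[C@@H]2CC1 | intermediate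
17 | 2,3,7-trioxabicyclo[2.2.1]hept-5-ene (furan endoperoxide) of 16, side chain on C5, bridgehead configuration unassigned (not isolated) | CC1=C(CC/C(=C/C[C@@H](O)C2=CC3OOC2O3)CO)[C@@]2(C)CCCC(C)(C)[C@@H]2CC1 | intermediate
18 | 5-hydroxy-4-{(1R,3Z)-1-hydroxy-4-(hydroxymethyl)-6-[(4aS,8aS)-2,5,5,8a-tetramethyl-3,4,4a,5,6,7,8,8a-octahydronaphthalen-1-yl]hex-3-en-1-yl}furan-2(5H)-one, C5 epimers (not isolated) | CC1=C(CC/C(=C/C[C@@H](O)C2=CC(=O)OC2O)CO)[C@@]2(C)CCCC(C)(C)[C@@H]2CC1 | intermediate
19 | 4-{(1R,3Z)-1-hydroxy-4-(hydroxymethyl)-6-[(4aS,8aS)-2,5,5,8a-tetramethyl-3,4,4a,5,6,7,8,8a-octahydronaphthalen-1-yl]hex-3-en-1-yl}furan-2(5H)-one (CNP0224983.2) | CC1=C(CC/C(=C/C[C@@H](O)C2=CC(=O)OC2)CO)[C@@]2(C)CCCC(C)(C)[C@@H]2CC1 | target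

Total step count: 9.
Longest linear sequence: 6 steps (5 to 19 through steps 4–9; equally 1 to 19 through steps 1–3 and 7–9).

Steps most likely to fail

Step 7. The alkyliron intermediate may undergo β-hydride elimination faster than it adds to the alkyne, or the alkoxide may fail to control which alkyne carbon receives the alkyl group. The bond would then be made by a B-alkyl Suzuki–Miyaura coupling, with the olefin geometry set beforehand. Setting out from diol 10, palladium-catalysed syn-hydrostannation (Bu3SnH, PdCl2(PPh3)2, THF), directed to the carbon next to the primary hydroxyl, would give (2E,5R)-5-(furan-3-yl)-2-(tributylstannyl)pent-2-ene-1,5-diol F1. Iododestannylation (I2, CH2Cl2, 0 °C) would give (2E,5R)-5-(furan-3-yl)-2-iodopent-2-ene-1,5-diol F2. Grignard reagent 12 (from bromide 4) would be trapped with B-methoxy-9-BBN to give the bromomagnesium B-methoxy-B-alkyl-9-borabicyclo[3.3.1]nonanate complex F3. Coupling of F3 with F2 (Pd(dppf)Cl2, AsPh3, K3PO4, DMF/H2O, rt) should proceed with retention of olefin geometry and rejoin the route at diol 16.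

Step 9. Singlet oxygen may attack the electron-rich tetrasubstituted Δ8(9) olefin in an ene reaction alongside the furan, or borohydride may reduce the butenolide further. The butenolide would then be made before the fragments are joined, on a substrate without electron-rich olefins. Setting out from diol 10, the vinyl iodide F2 (made through F1 as described above) would be photooxygenated (O2, hν, rose bengal, i-Pr2NEt, CH2Cl2, −78 °C) to 5-hydroxy-4-[(1R,3E)-1,5-dihydroxy-4-iodopent-3-en-1-yl]furan-2(5H)-one F4. Reduction (NaBH4, EtOH; then HCl) would give 4-[(1R,3E)-1,5-dihydroxy-4-iodopent-3-en-1-yl]furan-2(5H)-one F5. Coupling of F5 with the borinate complex F3 (Pd(dppf)Cl2, AsPh3, K3PO4, DMF, rt) should give target 19 directly.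

Step 1. Equilibration may stop short and leave Δ7 and exocyclic olefin isomers mixed with the Δ8(9) ester. The olefin would then be placed at the alcohol oxidation level instead. Setting out from 1, LiAlH4 reduction (THF, 0 °C to rt) would give (1R,2R,4aS,8aS)-1-(2-hydroxyethyl)-2,5,5,8a-tetramethyldecahydronaphthalen-2-ol F6. Selective acetylation of the primary hydroxyl (Ac2O, pyridine, 0 °C) would give 2-[(1R,2R,4aS,8aS)-2-hydroxy-2,5,5,8a-tetramethyldecahydronaphthalen-1-yl]ethyl acetate F7. Iodine-catalysed dehydration with equilibration of the olefin into the tetrasubstituted position (I2 cat., benzene, reflux) would give 2-[(4aS,8aS)-2,5,5,8a-tetramethyl-3,4,4a,5,6,7,8,8a-octahydronaphthalen-1-yl]ethyl acetate F8. Methanolysis (K2CO3, MeOH) would rejoin the route at alcohol 3.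

Further compounds
F1 | step 7 | (2E,5R)-5-(furan-3-yl)-2-(tributylstannyl)pent-2-ene-1,5-diol | OC/C(=C\C[C@@H](O)c1ccoc1)[Sn](CCCC)(CCCC)CCCC
F2 | step 7 | (2E,5R)-5-(furan-3-yl)-2-iodopent-2-ene-1,5-diol | OC/C(I)=C\C[C@@H](O)c1ccoc1
F3 | step 7 | bromomagnesium B-methoxy-B-{2-[(4aS,8aS)-2,5,5,8a-tetramethyl-3,4,4a,5,6,7,8,8a-octahydronaphthalen-1-yl]ethyl}-9-borabicyclo[3.3.1]nonanate | CC1=C(CC[B-]3(OC)C4CCCC3CCC4)[C@@]2(C)CCCC(C)(C)[C@@H]2CC1.[Mg+]Br
F4 | step 9 | 5-hydroxy-4-[(1R,3E)-1,5-dihydroxy-4-iodopent-3-en-1-yl]furan-2(5H)-one | OC/C(I)=C\C[C@@H](O)C1=CC(=O)OC1O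
F5 | step 9 | 4-[(1R,3E)-1,5-dihydroxy-4-iodopent-3-en-1-yl]furan-2(5H)-one | OC/C(I)=C\C[C@@H](O)C1=CC(=O)OC1
F6 | step 1 | (1R,2R,4aS,8aS)-1-(2-hydroxyethyl)-2,5,5,8a-tetramethyldecahydronaphthalen-2-ol | OCC[C@@H]1[C@@]2(C)CCCC(C)(C)[C@@H]2CC[C@@]1(C)O
F7 | step 1 | 2-[(1R,2R,4aS,8aS)-2-hydroxy-2,5,5,8a-tetramethyldecahydronaphthalen-1-yl]ethyl acetate | CC(=O)OCC[C@@H]1[C@@]2(C)CCCC(C)(C)[C@@H]2CC[C@@]1(C)O
F8 | step 1 | 2-[(4aS,8aS)-2,5,5,8a-tetramethyl-3,4,4a,5,6,7,8,8a-octahydronaphthalen-1-yl]ethyl acetate | CC1=C(CCOC(C)=O)[C@@]2(C)CCCC(C)(C)[C@@H]2CC1
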